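## Analysis of the target

Target 25 is a trans-fused decalin. Atoms are numbered C1–C10 around the bicycle (ring A: C1–C5 and C10; ring B: C5–C10); C11 is the formyl carbon on C9, C12 the ester carbonyl on C8, C13 and C14 the methyl groups on C10 and C4, and C15–C18 the chain on C4 with terminal methyls C19 and C20. β is the face of the two ring methyl groups. In this numbering the six stereocentres are 1S,3S,4S,5R,9R,10S: C13 and C14 are syn-diaxial on the β face, H5 is α, the C1 hydroxyl is axial (α), the C3 chlorine equatorial (β, cis to C14) and the C9 formyl group equatorial (β). C4 and C10 are quaternary and flank C5, so the three most crowded centres are contiguous. The sensitive groups are the β,γ-unsaturated aldehyde (acidic H9, so epimerisation or migration of the C7=C8 bond), the tertiary allylic alcohol at C18 (ionises in acid), the C1/C3 chlorohydrin (fragmentation or elimination with strong base) and the enoate. Two centres resist the obvious late-stage chemistry: an equatorial chloride at the neopentyl C3 cannot come from substitution, and conjugate hydrochlorination of a C1 enone would bring chlorine in axially, anti to C14; likewise hydride reduction of a C1 ketone in the decalin favours the equatorial alcohol. The strategy rests on C13: it is the reduced form of an exocyclic methylene on C10, so hydrogen-atom transfer gives a tertiary C10 radical that forms C9–C10, and the C8 enolate that follows closes ring B onto a C7 aldehyde on the C5 arm.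

## Retrosynthetic reasoning

**25 from 24.** Only the acetal C–O bonds at C11 are cut. The free aldehyde is unveiled last because it would not survive base or nucleophiles; the forward step must be a mild hydrolysis that spares the C18 alcohol.

**24 back to 20.** The C18–methyl bond and the C16=C17 bond are cut, leading through enone 23 and aldehyde 22 to alcohol 21 and its silyl ether 20. Building the chain late keeps a second alkene and an acid-labile alcohol out of the radical steps. Forward, a stabilised Wittig olefination must give the E alkene and a methyl nucleophile must add to the ketone without touching the C12 ester.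

**20 from 18 (through mesylate 19).** The C7=C8 bond is traced to the β-hydroxy ester. No skeletal bond is cut; the gain is that C7 and C8 need no stereocontrol, since both centres disappear in the elimination.

**18 from 17.** The C3–H bond is cut, giving the chloro alkene. This reverses the usual order at C3: chlorine is already in place as a vinylic substituent, and the stereocentre is created when hydrogen, the small partner, arrives last on the open α face. The forward reaction must be a hydrogenation that keeps the C–Cl bond. The axial C1 hydroxyl reinforces the outcome, because a 3α chloride would be 1,3-diaxial to it.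

**17 from 15 and 16 (key disconnection).** C9–C10 and C7–C8 are cut. Ring B, two skeletal bonds and four stereocentres fall away, and the quaternary C10 becomes a methylene. C11 travels in 16 as an acetal so that the radical adds β to the ester and not β to an aldehyde. Forward, hydrogen-atom transfer must choose the exocyclic alkene, C9 must bond on the α face of C10, and the enolate must reach the C7 aldehyde. The C1 hydroxyl is left free in 15 because a small axial group on the α face does not hinder that approach.

**15 from 14, and 14 from 13.** The arm ester is the latent C7 aldehyde, and the C1–H bond is cut back to the ketone. Setting C1 on the monocycle by reagent control avoids a late reduction beside C13. Everything before 13 is racemic, because dione 2 has a mirror plane, so this reduction is also where the enantiomers are parted.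

**13 from 10 (through 11 and 12), and 10 from 9.** The C10=CH2 bond comes from a Mannich methylenation of the kinetic enolate. The C3–Cl bond comes from the vinylogous ester: its C3 carbonyl oxygen is exchanged for chlorine while the C1 enol ether becomes the ketone. This places chlorine regiospecifically at the hindered carbon, which direct chlorination of the 1,3-dione would not do.

**9 back to 5 (through 8, 7 and diol 6).** The silyloxyethyl chain is a shortened allyl group; a two-carbon oxygenated chain is used because a terminal alkene would not survive the two radical steps.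

**5 from 4, 4 from 3.** C4–C15 and C4–C14 are cut as two enolate alkylations. The order matters: methyl first, then the allyl group anti to the C5 arm, which fixes C4 relative to C5.

**3 from 2, 2 from 1.** Enol ether formation and partial hydrogenation of the resorcinol. All ring A carbons and the C6–C7 arm come from 1.

## Alternatives that were turned down

**Alternative 1:** Ring B is cut at C8–C9 and C5–C10, giving the dienyl β-keto ester A2 (methyl (4E)-6-methyl-3-oxohepta-4,6-dienoate) and the acetal enal A3 ((2E)-4,4-dimethoxy-2-methylbut-2-enal). Forward, a mild carbonate base lets the dienolate of A2 add through C8 to C9 of A3; the aldehyde enolate then closes from C10 onto C5 (double Michael) to give A1.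
- For: two small achiral pieces, purely two-electron chemistry, and C5, C9 and C10 set in one operation. On convergence and on the kinetics of the bond-forming step it is stronger than a radical addition to a β-substituted acceptor.
- Against: in A1 ring A exists only as a formyl group (C1) and an isopropenyl group (C4, C3, C14). The quaternary C4 with its chain, the C3 chloride and the C1 carbinol must all be made in a later ring closure, where C4 becomes stereogenic without a control element as dependable as alkylation next to C5. The absolute configuration would need an asymmetric catalyst for the double Michael, and the C7 oxygen must still be removed.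
- Comparison: the chosen route spends its early steps on ring A, where C1, C3, C4 and C5 can be handled on a monocycle, and then uses those centres to steer C10 and C9.

**Alternative 2:** Ring A of A4 is derived from the five-membered ring of a trans-hydrindanone, taken as its C1=C3 silyl enol ether A5. Forward, A5 is cyclopropanated with a zinc carbenoid and the siloxycyclopropane is opened in the same flask by a one-electron iron chloride oxidant; the ring-enlarged C3 radical takes up chlorine to give A4 (C1 ketone, C3 chloride).
- For: the C1 carbonyl and the C3–Cl bond arrive together, late, with unambiguous regiochemistry. On that point it is stronger than the chosen route, which relies on a transposing chlorination of 9.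
- Against: chlorine is delivered last to a C3 radical whose β face is screened by the axial C14 methyl, so the axial 3α chloride is the expected product. The C1 ketone must then be reduced to the axial alcohol against the bias of C13. The allyl group competes for the carbenoid, and a trans-hydrindanone carrying both quaternary centres is itself hard to reach.
- Comparison: the chosen route puts chlorine in first and hydrogen last at C3, and sets C1 by reagent control on a monocycle.

**Alternative 3:** Only C8–C9 is cut. The precursor A7 has the complete ring A, a C7/C8 β-keto ester arm on C5 and a C9=C11 methyl enol ether on C10. Forward, anodic oxidation of the keto ester enol gives an electrophilic C8 radical that adds 6-exo to C9; the C11 cation is trapped by the alcohol solvent as the acetal, giving A6.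
- For: the radical addition is polarity-matched and intramolecular, hence faster and more selective than the bimolecular addition chosen here; it needs no reagent, gives the C11 acetal directly, and leaves a short endgame because chain and chloride are already present.
- Against: A7 already contains the quaternary C10 beside C5 and C4, so the three contiguous centres that are the real problem must be built by other chemistry. The side-chain alkene and the tertiary allylic silyl ether must survive anodic, acid-generating conditions, and the C7 ketone must afterwards be reduced and eliminated.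
- Comparison: the chosen key step creates C10 in the ring-forming event from a methylene and forms two bonds, at the price of a bimolecular radical addition.

Key step: step 12

Remarks. TBS is tert-butyl(dimethyl)silyl. Compounds 3–13 are racemic; their names and SMILES show the enantiomer that leads to 25. It is assumed that 1, 16 and all reagents are purchased.

## Route

Step 1
Reactants: 1 methyl 2-(3,5-dihydroxyphenyl)acetate
Product: 2 methyl 2-(3,5-dioxocyclohexyl)acetate
Conditions: H2 (5 bar), Rh/Al2O3, NaOH (1.0 equiv), H2O, 25 °C; then HCl to pH 2
Reagents that add atoms: none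
Why: Partial hydrogenation of a resorcinol monoanion stops at the enolate of the cyclohexane-1,3-dione, a standard route to such diones; any ester hydrolysed by the base is re-formed in step 2.

Step 2
Reactants: 2 methyl 2-(3,5-dioxocyclohexyl)acetate
Product: 3 racemic methyl 2-(3-methoxy-5-oxocyclohex-3-en-1-yl)acetate
Conditions: HC(OMe)3, MeOH, p-TsOH (cat.), 50 °C
Reagents that add atoms: trimethyl orthoformate, COC(OC)OC; methanol, CO
Why: Acid-catalysed enol ether formation from a 1,3-dione (vinylogous ester synthesis); the two carbonyls are enantiotopic, so 3 is racemic, with C3 as ketone and C1 as masked carbonyl.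

Step 3
Reactants: 3 racemic methyl 2-(3-methoxy-5-oxocyclohex-3-en-1-yl)acetate
Product: 4 racemic 4α-methyl vinylogous ester (methyl trans to the C5 arm)
Conditions: LDA (1.05 equiv), THF, −78 °C; MeI, −78 to −20 °C
Reagents that add atoms: iodomethane, CI
Why: Stork–Danheiser alkylation: kinetic deprotonation of a vinylogous ester occurs at C4, α to the C3 ketone, which is more acidic than the ester arm; the configuration at C4 is erased in step 4, so only the regiochemistry matters.

Step 4
Reactants: 4 racemic 4α-methyl vinylogous ester
Product: 5 racemic 4β-methyl-4α-allyl vinylogous ester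
Conditions: LDA (1.1 equiv), THF, −78 °C; allyl bromide, DMPU, −78 to 0 °C
Reagents that add atoms: allyl bromide, C=CCBr
Why: Second Stork–Danheiser alkylation; in the C3/C4 enolate the C5 arm sits pseudoaxial to avoid A(1,2) strain with the C4 methyl, so the allyl group enters on the opposite face. This sets the quaternary C4 relative to C5 (chain trans, methyl cis to the arm).

Step 5
Reactants: 5 racemic 4β-methyl-4α-allyl vinylogous ester
Product: 7 racemic C16 aldehyde (4α-(2-oxoethyl) vinylogous ester), via vicinal diol 6 (not isolated)
Conditions: OsO4 (2 mol %), NaIO4, 2,6-lutidine, dioxane–H2O, 25 °C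
Reagents that add atoms: sodium periodate (oxygen donor by way of catalytic OsO4), [Na+].[O-]I(=O)(=O)=O
Why: Lemieux–Johnson cleavage; OsO4 dihydroxylates the electron-neutral terminal alkene far faster than the push–pull alkene of the vinylogous ester, and periodate cleaves the diol.

Step 6
Reactants: 7 racemic C16 aldehyde
Product: 8 racemic C16 alcohol (4α-(2-hydroxyethyl) vinylogous ester)
Conditions: NaBH4, MeOH, −20 °C
Reagents that add atoms: none
Why: Chemoselective borohydride reduction of an aldehyde; the vinylogous ester carbonyl and the methyl ester are inert under these conditions.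

Step 7
Reactants: 8 racemic C16 alcohol
Product: 9 racemic C16 TBS ether of the vinylogous ester
Conditions: TBSCl, imidazole, DMF, 25 °C
Reagents that add atoms: tert-butyl(chloro)dimethylsilane, CC(C)(C)[Si](C)(C)Cl
Why: Standard silylation of a primary alcohol; the ether has to last through the radical steps and is removed in step 15.

Step 8
Reactants: 9 racemic C16 TBS ether of the vinylogous ester
Product: 10 racemic chloro enone (C1 ketone, C2=C3–Cl)
Conditions: (COCl)2 (1.5 equiv), CH2Cl2, 0 to 25 °C; then aq. NaHCO3
Reagents that add atoms: oxalyl chloride, O=C(Cl)C(=O)Cl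
Why: Deoxychlorination of a vinylogous ester (Vilsmeier-type activation): the only nucleophilic oxygen is the C3 carbonyl oxygen, chloride replaces the activated oxygen at C3, and loss of the O-methyl group leaves the C1 ketone. Chlorine thus ends on the hindered carbon next to C4, with the same transposition as in a Stork–Danheiser sequence.

Step 9
Reactants: 10 racemic chloro enone
Product: 13 racemic chloro dienone (C10 exocyclic methylene), via Mannich base 11 (not isolated), via trimethylammonium iodide 12 (not isolated)
Conditions: LDA, THF, −78 °C; CH2=NMe2+ I−, −78 to 0 °C; MeI, CH2Cl2; aq. NaHCO3, 25 °C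
Reagents that add atoms: N,N-dimethylmethyleneiminium iodide (Eschenmoser's salt), C=[N+](C)C.[I-]
Why: Mannich methylenation: the kinetic enolate can only form at C10 (C2 is vinylic), and quaternisation followed by elimination gives the α-methylene ketone. Compound 13 is a reactive cross-conjugated dienone and is used at once.

Step 10
Reactants: 13 racemic chloro dienone
Product: 14 (1S)-chloro dienol (1α-hydroxyl trans to the 5β arm; single enantiomer)
Conditions: (R)-Me-CBS oxazaborolidine ((R)-1-methyl-3,3-diphenylhexahydropyrrolo[1,2-c][1,3,2]oxazaborole, 0.3 equiv), catecholborane, toluene, −78 °C; chromatography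
Reagents that add atoms: none
Why: Corey–Bakshi–Shibata reduction: the catalyst treats the fully substituted C10 side as the large group and the C2–H side as the small one and should give the (1S)-carbinol from both enantiomers of 13. The enantiomer with the target configuration at C4 and C5 gives 14; its mirror-image partner gives the diastereomer with the hydroxyl cis to the arm, which is separated, so the step sets C1 and resolves the series.

Step 11
Reactants: 14 (1S)-chloro dienol
Product: 15 hydroxy aldehyde (ring A with C10 methylene, free 1α-hydroxyl, C2=C3–Cl, C4 methyl and silyloxyethyl, 2-oxoethyl arm on C5)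
Conditions: i-Bu2AlH (2.5 equiv), CH2Cl2, −78 °C; Rochelle salt
Reagents that add atoms: none
Why: Partial reduction of a methyl ester to the aldehyde through the stable tetrahedral aluminium intermediate at low temperature; the first equivalent is consumed by the hydroxyl. The 1,3-trans arrangement of hydroxyl and arm prevents lactol formation.

Step 12
Reactants: 15 hydroxy aldehyde; 16 methyl (2E)-4,4-dimethoxybut-2-enoate
Product: 17 annulation product (trans-decalin: 1α-OH, C2=C3–Cl, 7β-OH, 8α-CO2Me, 9β-CH(OMe)2, 10β-methyl)
Conditions: Fe(acac)3 (30 mol %), PhSiH3 (2.5 equiv, slow addition), 16 (3 equiv), Na2HPO4, EtOH–(CH2OH)2 (5:1), 40 °C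
Reagents that add atoms: none
Why: Fe(acac)3 (trivalent iron) and PhSiH3 form an iron hydride that transfers a hydrogen atom to the terminal carbon of the exocyclic alkene of 15, which creates the C13 methyl group and a tertiary, nucleophilic C10 radical. This radical adds to C9, the β-carbon of 16 (Giese addition); the α-ester radical is reduced by divalent iron to the C8 enolate, which attacks the C7 aldehyde, so the closest known reaction type is the hydrogen-atom-transfer-initiated radical–polar crossover annulation (Giese addition followed by aldol). Ring B is closed in the polar step, a 6-(enolexo)-exo-trig aldol through a chair, after the intermolecular C9–C10 bond has been made. C10: the β face of the radical is blocked by the syn-axial C14 methyl, whereas the α face carries only H5 and the small free C1 hydroxyl, so C9 bonds from the α face, C13 ends axial and the ring fusion is trans. C9: it is set in the open transition state of the radical addition, where the acetal should take the sector between C13 and C1, helped by a hydrogen bond from the C1 hydroxyl; only this adduct can close through a chair with the acetal equatorial, while its epimer would stay as an open-chain ester and be removed. C8 and C7: the chair aldol places ester and hydroxyl equatorial, and both centres are erased in step 14. The step needs hydrogen transfer to the 1,1-disubstituted alkene and not to the chloro alkene, and addition faster than reduction or homoallyl rearrangement of the radical; the unhindered terminal CH2, the excess of 16 and slow addition of the silane should secure this.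

Step 13
Reactants: 17 annulation product
Product: 18 3β-chloride (ring A saturated, C3 chlorine equatorial)
Conditions: Mn(dpm)3 (10 mol %), PhSiH3 (2 equiv), t-BuOOH (1.5 equiv), i-PrOH, 25 °C
Reagents that add atoms: none
Why: Mukaiyama-type hydrogen-atom-transfer hydrogenation: a manganese hydride adds hydrogen to C2 and gives the α-chloro C3 radical, which takes its second hydrogen on the α face, anti to the axial C14 methyl. Chlorine is thereby left equatorial (3β), the arrangement that also avoids a 1,3-diaxial clash with the 1α-hydroxyl; the radical pathway keeps the C–Cl bond that palladium catalysts would cleave.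

Step 14
Reactants: 18 3β-chloride
Product: 20 C7=C8 enoate, via C7 mesylate 19 (not isolated)
Conditions: MsCl (1.2 equiv), Et3N, CH2Cl2, −20 °C; then DBU, 25 to 40 °C
Reagents that add atoms: none
Why: Selective sulfonylation of the unhindered equatorial C7 hydroxyl (the axial C1 hydroxyl beside the quaternary C10 reacts far more slowly), then E1cB elimination through the C8 ester enolate; this removes the C7 and C8 stereocentres.

Step 15
Reactants: 20 C7=C8 enoate
Product: 21 C16 alcohol (1α,16-diol)
Conditions: HF·pyridine, pyridine, THF, 0 °C
Reagents that add atoms: none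
Why: Fluoride-mediated cleavage of a primary TBS ether; buffering with pyridine protects the dimethyl acetal.

Step 16
Reactants: 21 C16 alcohol
Product: 22 C16 aldehyde
Conditions: TEMPO (10 mol %), PhI(OAc)2, CH2Cl2, 25 °C
Reagents that add atoms: none
Why: Oxoammonium oxidation, which is selective for the primary alcohol over the hindered axial secondary C1 alcohol and does not over-oxidise.

Step 17
Reactants: 22 C16 aldehyde
Product: 23 (E)-enone (C16=C17, C18 methyl ketone)
Conditions: Ph3P=CHC(O)CH3, toluene, 70 °C
Reagents that add atoms: 1-(triphenyl-λ5-phosphanylidene)propan-2-one, CC(=O)C=P(c1ccccc1)(c1ccccc1)c1ccccc1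
Why: Wittig olefination with a stabilised ylide, which gives the E alkene and tolerates the free hydroxyl, the enoate, the chloride and the acetal.

Step 18
Reactants: 23 (E)-enone
Product: 24 dimethyl acetal of the target (C18 tertiary alcohol)
Conditions: MeMgBr (3 equiv), CeCl3 (3 equiv), THF, −78 °C; aq. NH4Cl
Reagents that add atoms: methylmagnesium bromide, C[Mg]Br
Why: Organocerium 1,2-addition to the enone carbonyl; at −78 °C the ketone reacts far faster than the conjugated C12 ester, and the low basicity of the cerium reagent spares the chlorohydrin.

Step 19
Reactants: 24 dimethyl acetal of the target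
Product: 25 target, methyl (1S,3S,4S,5R,9R,10S)-3-chloro-9-formyl-1-hydroxy-4-[(2E)-4-hydroxy-4-methylpent-2-en-1-yl]-4,10-dimethyl decal-7-ene-8-carboxylate (route numbering)
Conditions: PPTS (cat.), acetone–H2O (10:1), 40 °C
Reagents that add atoms: water, O
Why: Mild acid-catalysed acetal hydrolysis; the equatorial C9 aldehyde is the stable epimer, and the weak acid should leave the tertiary allylic alcohol and the position of the C7=C8 bond untouched.

## Compound list

1 | methyl 2-(3,5-dihydroxyphenyl)acetate | COC(=O)Cc1cc(O)cc(O)c1 | starting material
2 | methyl 2-(3,5-dioxocyclohexyl)acetate | COC(=O)CC1CC(=O)CC(=O)C1 | intermediate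
3 | methyl 2-(3-methoxy-5-oxocyclohex-3-en-1-yl)acetate, racemic (C3 ketone, C1 methoxy enol ether, arm on C5) | COC(=O)C[C@H]1CC(=O)C=C(OC)C1 | intermediate
4 | methyl 2-(5-methoxy-2-methyl-3-oxocyclohex-4-en-1-yl)acetate, racemic, methyl trans to the arm (4α-methyl) | COC(=O)C[C@H]1[C@H](C)C(=O)C=C(OC)C1 | intermediate
5 | methyl 2-[5-methoxy-2-methyl-3-oxo-2-(prop-2-en-1-yl)cyclohex-4-en-1-yl]acetate, racemic, 4β-methyl, 4α-allyl, 5β-arm | COC(=O)C[C@H]1[C@](C)(CC=C)C(=O)C=C(OC)C1 | intermediate
6 | methyl 2-[2-(2,3-dihydroxypropyl)-5-methoxy-2-methyl-3-oxocyclohex-4-en-1-yl]acetate, racemic, carbinol epimers, not isolated | COC(=O)C[C@H]1[C@](C)(CC(O)CO)C(=O)C=C(OC)C1 | intermediate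
7 | methyl 2-[5-methoxy-2-methyl-3-oxo-2-(2-oxoethyl)cyclohex-4-en-1-yl]acetate, racemic | COC(=O)C[C@H]1[C@](C)(CC=O)C(=O)C=C(OC)C1 | intermediate
8 | methyl 2-[2-(2-hydroxyethyl)-5-methoxy-2-methyl-3-oxocyclohex-4-en-1-yl]acetate, racemic | COC(=O)C[C@H]1[C@](C)(CCO)C(=O)C=C(OC)C1 | intermediate
9 | methyl 2-[2-(2-TBS-oxyethyl)-5-methoxy-2-methyl-3-oxocyclohex-4-en-1-yl]acetate, racemic | COC(=O)C[C@H]1[C@](C)(CCO[Si](C)(C)C(C)(C)C)C(=O)C=C(OC)C1 | intermediate
10 | methyl 2-[2-(2-TBS-oxyethyl)-3-chloro-2-methyl-5-oxocyclohex-3-en-1-yl]acetate, racemic (C1 ketone, C2=C3–Cl) | COC(=O)C[C@H]1[C@](C)(CCO[Si](C)(C)C(C)(C)C)C(Cl)=CC(=O)C1 | intermediate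
11 | Mannich base: 10 with a (dimethylamino)methyl group on C10, racemic, C10 epimers, not isolated | COC(=O)C[C@H]1[C@](C)(CCO[Si](C)(C)C(C)(C)C)C(Cl)=CC(=O)C1CN(C)C | intermediate
12 | trimethylammonium iodide of 11, not isolated | COC(=O)C[C@H]1[C@](C)(CCO[Si](C)(C)C(C)(C)C)C(Cl)=CC(=O)C1C[N+](C)(C)C.[I-] | intermediate
13 | methyl 2-[2-(2-TBS-oxyethyl)-3-chloro-2-methyl-6-methylidene-5-oxocyclohex-3-en-1-yl]acetate, racemic | COC(=O)C[C@H]1[C@](C)(CCO[Si](C)(C)C(C)(C)C)C(Cl)=CC(=O)C1=C | intermediate
14 | methyl 2-[2-(2-TBS-oxyethyl)-3-chloro-5-hydroxy-2-methyl-6-methylidenecyclohex-3-en-1-yl]acetate; (1S) in route numbering, 1α-OH, 4β-methyl, 4α-chain, 5β-arm | COC(=O)C[C@H]1[C@](C)(CCO[Si](C)(C)C(C)(C)C)C(Cl)=C[C@H](O)C1=C | intermediate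
15 | 2-[2-(2-TBS-oxyethyl)-3-chloro-5-hydroxy-2-methyl-6-methylidenecyclohex-3-en-1-yl]acetaldehyde; same configuration as 14 | O=CC[C@H]1[C@](C)(CCO[Si](C)(C)C(C)(C)C)C(Cl)=C[C@H](O)C1=C | intermediate
16 | methyl (2E)-4,4-dimethoxybut-2-enoate | COC(OC)/C=C/C(=O)OC | starting material
17 | trans-decalin annulation product: 3-chloro-2-ene, 1α-OH, 4β-methyl, 4α-(2-TBS-oxyethyl), 5α-H, 7β-OH, 8α-CO2Me, 9β-CH(OMe)2, 10β-methyl | COC(=O)[C@@H]1[C@@H](O)C[C@H]2[C@](C)(CCO[Si](C)(C)C(C)(C)C)C(Cl)=C[C@H](O)[C@]2(C)[C@H]1C(OC)OC | intermediate
18 | as 17 but ring A saturated with 3β-chlorine (equatorial) | COC(=O)[C@@H]1[C@@H](O)C[C@H]2[C@](C)(CCO[Si](C)(C)C(C)(C)C)[C@@H](Cl)C[C@H](O)[C@]2(C)[C@H]1C(OC)OC | intermediate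
19 | C7 methanesulfonate of 18, not isolated | COC(=O)[C@@H]1[C@@H](OS(C)(=O)=O)C[C@H]2[C@](C)(CCO[Si](C)(C)C(C)(C)C)[C@@H](Cl)C[C@H](O)[C@]2(C)[C@H]1C(OC)OC | intermediate
20 | C7=C8 enoate: 1α-OH, 3β-Cl, 4α-(2-TBS-oxyethyl), 9β-CH(OMe)2 | COC(=O)C1=CC[C@H]2[C@](C)(CCO[Si](C)(C)C(C)(C)C)[C@@H](Cl)C[C@H](O)[C@]2(C)[C@H]1C(OC)OC | intermediate
21 | as 20 with free C16 hydroxyl (4α-(2-hydroxyethyl)) | COC(=O)C1=CC[C@H]2[C@](C)(CCO)[C@@H](Cl)C[C@H](O)[C@]2(C)[C@H]1C(OC)OC | intermediate
22 | as 20 with C16 aldehyde (4α-(2-oxoethyl)) | COC(=O)C1=CC[C@H]2[C@](C)(CC=O)[C@@H](Cl)C[C@H](O)[C@]2(C)[C@H]1C(OC)OC | intermediate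
23 | as 20 with 4α-[(2E)-4-oxopent-2-en-1-yl] chain | COC(=O)C1=CC[C@H]2[C@](C)(C/C=C/C(C)=O)[C@@H](Cl)C[C@H](O)[C@]2(C)[C@H]1C(OC)OC | intermediate
24 | C11 dimethyl acetal of the target, with 4α-[(2E)-4-hydroxy-4-methylpent-2-en-1-yl] chain | COC(=O)C1=CC[C@H]2[C@](C)(C/C=C/C(C)(C)O)[C@@H](Cl)C[C@H](O)[C@]2(C)[C@H]1C(OC)OC | intermediate
25 | target: C7=C8 enoate, 1α-OH, 3β-Cl, 4β-methyl, 4α-[(2E)-4-hydroxy-4-methylpent-2-en-1-yl], 5α-H, 9β-CHO, 10β-methyl; (1S,3S,4S,5R,9R,10S) in route numbering | COC(=O)C1=CC[C@H]2[C@](C)(C/C=C/C(C)(C)O)[C@@H](Cl)C[C@H](O)[C@]2(C)[C@H]1C=O | target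

## Step count and risk

Total step count: 19. Longest linear sequence: 19 steps (1 to 25; 16 is bought).

**Step 12 (key step).** The hindered C10 radical may be reduced to C10–H, or rearrange through 3-exo attack on the neighbouring chloro alkene, before it adds to the β-substituted enoate. The second weakness is poor facial discrimination at C9 in the open transition state. The fallback makes the C7–C8 bond first and forms C9–C10 intramolecularly. It sets out from 15. The alkynoate methyl 4,4-dimethoxybut-2-ynoate F1 is hydroaluminated with i-Bu2AlH–HMPA, and the resulting α-aluminated enoate adds to the C7 aldehyde to give the hydroxyalkyl enoate F2 (C7 epimers), in which the C8=C9 bond is tied to the C5 arm. The same Fe(acac)3/PhSiH3 conditions then trigger a 6-endo cyclisation of the C10 radical onto C9 through a chair with the acetal equatorial, giving F3 as a mixture at C7 and C8. Hydrogenation as in step 13 gives F4, and mesylation–elimination as in step 14 removes the stray centres, so the route is rejoined at 20.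

**Step 8.** Chloride attack at the hindered C3 of the activated vinylogous ester may be slow, so that demethylation to the 1,3-dione takes over and chlorination then goes to the C1 carbonyl. The fallback fixes the regiochemistry through an enol triflate. It sets out from 9. Deprotonation at C10 (LDA; C4 is blocked) and O-sulfonylation with PhNTf2 give the dienyl triflate F5. Oxalic acid in wet THF hydrolyses its enol ether to the β-triflyloxy enone F6, and LiCl in DMF exchanges triflate for chloride by addition–elimination, returning to 10.

**Step 10.** Reagent control may be incomplete in the mismatched half of the racemate, which would erode the enantiomeric purity of 14, or the two diastereomers may separate poorly.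

**Step 13.** Chlorine may be lost reductively, or the C3 radical may take up hydrogen with incomplete facial control. The fallback is hydroxyl-directed homogeneous hydrogenation of 17 with [Ir(cod)(PCy3)(py)]PF6 and H2 in CH2Cl2. The 1α-hydroxyl binds iridium and both hydrogens arrive on the α face, giving 18 directly; no new compound is involved.

## Further compounds

F1 | step 12 | methyl 4,4-dimethoxybut-2-ynoate (reagent of the fallback) | COC(OC)C#CC(=O)OC
F2 | step 12 | hydroxyalkyl enoate: 15 with C7 as carbinol bonded to C8 of a methyl 2-ylidene-4,4-dimethoxybutanoate unit (C7 epimers) | COC(=O)/C(=C\C(OC)OC)C(O)C[C@H]1[C@](C)(CCO[Si](C)(C)C(C)(C)C)C(Cl)=C[C@H](O)C1=C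
F3 | step 12 | annulation product as a mixture of C7 and C8 epimers of 17 | COC(=O)C1C(O)C[C@H]2[C@](C)(CCO[Si](C)(C)C(C)(C)C)C(Cl)=C[C@H](O)[C@]2(C)[C@H]1C(OC)OC
F4 | step 12 | 3β-chloride as a mixture of C7 and C8 epimers of 18 | COC(=O)C1C(O)C[C@H]2[C@](C)(CCO[Si](C)(C)C(C)(C)C)[C@@H](Cl)C[C@H](O)[C@]2(C)[C@H]1C(OC)OC
F5 | step 8 | dienyl triflate: methyl 2-[2-(2-TBS-oxyethyl)-5-methoxy-2-methyl-3-(trifluoromethylsulfonyloxy)cyclohexa-3,5-dien-1-yl]acetate, racemic | COC(=O)C[C@H]1[C@](C)(CCO[Si](C)(C)C(C)(C)C)C(OS(=O)(=O)C(F)(F)F)=CC(OC)=C1
F6 | step 8 | β-triflyloxy enone: 10 with trifluoromethylsulfonyloxy in place of chlorine, racemic | COC(=O)C[C@H]1[C@](C)(CCO[Si](C)(C)C(C)(C)C)C(OS(=O)(=O)C(F)(F)F)=CC(=O)C1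
F0 | step 13 | none | none
A1 | alternative 1 | methyl 6-(dimethoxymethyl)-5-formyl-2-hydroxy-5-methyl-4-(prop-1-en-2-yl)cyclohex-1-ene-1-carboxylate | COC(=O)C1=C(O)C[C@@H](C(C)=C)[C@](C)(C=O)[C@H]1C(OC)OC
A2 | alternative 1 | methyl (4E)-6-methyl-3-oxohepta-4,6-dienoate | COC(=O)CC(=O)/C=C/C(C)=C
A3 | alternative 1 | (2E)-4,4-dimethoxy-2-methylbut-2-enal | COC(OC)/C=C(\C)C=O
A4 | alternative 2 | trans-decalin C1 ketone with 3β-chloride, C4 allyl and C9 silyloxymethyl | COC(=O)C1=CC[C@H]2[C@](C)(CC=C)[C@@H](Cl)CC(=O)[C@]2(C)[C@H]1CO[Si](c3ccccc3)(c4ccccc4)C(C)(C)C
A5 | alternative 2 | C1=C3 trimethylsilyl enol ether of the corresponding trans-hydrindanone | COC(=O)C1=CC[C@H]2[C@](C)(CC=C)C=C(O[Si](C)(C)C)[C@]2(C)[C@H]1CO[Si](c3ccccc3)(c4ccccc4)C(C)(C)C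
A6 | alternative 3 | trans-decalin with enolised C7/C8 keto ester and C9 dimethyl acetal | COC(=O)C1=C(O)C[C@H]2[C@](C)(C/C=C/C(C)(C)O[Si](CC)(CC)CC)[C@@H](Cl)C[C@H](O[Si](C)(C)C(C)(C)C)[C@]2(C)[C@H]1C(OC)OC
A7 | alternative 3 | ring A with complete side chain, C5 β-keto ester arm and C10 (E)-2-methoxyvinyl group | COC(=O)CC(=O)C[C@H]1[C@](C)(C/C=C/C(C)(C)O[Si](CC)(CC)CC)[C@@H](Cl)C[C@H](O[Si](C)(C)C(C)(C)C)[C@]1(C)/C=C/OC
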